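**Plan**

- Retrosynthesis: the four aryl O–CH2OMe protecting bonds are cut first, then C2–Br (traced back to C2–N) and C3–Br of each ring. Next the ring bonds C1–C2 and C2–C3 of both benzene rings are cut, which removes C2 with its nitrogen as nitromethane (one molecule per ring) and leaves two 4-pyranones. Last, one CH2–O bond of the central ether is cut.
- Enabling feature: each ring is numbered C1 (bears the benzylic CH2), C2 and C3 (Br), C4 and C5 (OH), C6 (H). The run C1(CH2O)–C6(H)–C5(O)–C4(O)–C3 is then the chain of ring carbons C2 to C6 of kojic acid with both oxygens in place. Only C2 is absent, and the pyranone ring oxygen sits exactly where it belongs.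
- Forward: the chain is joined first, by Williamson etherification of two MOM-protected kojate halves. Both benzene rings then arise together in one operation, in which two molecules of nitromethane supply C2 of the two rings and the two ring oxygens leave as water.
- Endgame: the new phenols are capped, the nitro groups become amines that steer bromine to C3, nitrogen is exchanged for bromine at C2, and the four acetals are removed.
- Stereochemistry: the target is achiral, with no stereocentre and no stereogenic double bond, so nothing has to be set.

Key step: step 4

Remark: the 2-nitrobenzyl ethers in the middle of the route are photolabile and the aminobenzyl ethers are oxidisable, so these stages are handled in amber glassware under inert gas.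

**Route**

Step 1
Reactants: 1 kojic acid
Product: 2 2-(hydroxymethyl)-5-(methoxymethoxy)-4H-pyran-4-one
Conditions: MOMCl, K2CO3, acetone, 0 °C to rt
Reagents that add atoms: chloromethyl methyl ether (MOMCl), COCCl
Why: K2CO3 deprotonates only the acidic enolic 5-OH, and this oxyanion is O-alkylated by the acetal chloride (Williamson-type alkylation) far faster than the neutral primary alcohol, the same selectivity that is used routinely for 5-O-benzylation of kojic acid.

Step 2
Reactants: 3 chlorokojic acid
Product: 4 2-(chloromethyl)-5-(methoxymethoxy)-4H-pyran-4-one
Conditions: MOMCl, K2CO3, acetone, 0 °C to rt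
Reagents that add atoms: chloromethyl methyl ether (MOMCl), COCCl
Why: The enolate oxygen is O-alkylated by the highly electrophilic chloromethyl ether much faster than by the less reactive CH2Cl arm of a second molecule, so the chloride should be kept for the next step.

Step 3
Reactants: 2 2-(hydroxymethyl)-5-(methoxymethoxy)-4H-pyran-4-one; 4 2-(chloromethyl)-5-(methoxymethoxy)-4H-pyran-4-one
Product: 5 bis{[5-(methoxymethoxy)-4-oxo-4H-pyran-2-yl]methyl} ether
Conditions: NaH, THF/DMF, 0 °C; then 4, n-Bu4NI (cat.), 0 °C to rt
Reagents that add atoms: none
Why: Williamson ether synthesis, in which the primary alkoxide of 2 displaces chloride by SN2 at the activated allylic-type CH2Cl of 4 (speeded by in situ iodide exchange); with both O5 positions blocked as acetals the only nucleophilic oxygen is the one wanted.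

Step 4
Reactants: 5 bis{[5-(methoxymethoxy)-4-oxo-4H-pyran-2-yl]methyl} ether; 6 nitromethane (two molar equivalents are consumed, one per pyranone ring; used in excess)
Product: 7 bis[5-hydroxy-4-(methoxymethoxy)-2-nitrobenzyl] ether
Conditions: MeNO2 (excess), KOt-Bu, t-BuOH/THF, rt to 60 °C; then AcOH
Reagents that add atoms: nitromethane, C[N+](=O)[O-] (the second molar equivalent of 6; each new benzene ring takes up one molecule)
Why: For each pyranone one molecule of 6 is used: its potassium nitronate adds in Michael fashion to an alpha-carbon of the ring (C6 or C2), the 2H-pyran-4-olate so formed opens by retro-oxa-Michael cleavage of the ring C–O bond to a 1,3-dicarbonyl enolate carrying a CH2NO2 end, the nitronate regenerated there adds to the freed carbonyl, and loss of water with enolisation of the old C4 ketone gives the 4-nitrophenolate, so that the nitromethane carbon ends up bonded to the former C2 and C6 of the pyranone (arene C1 and C3) and the ring oxygen leaves as water; the overall equation is 5 + 2 MeNO2 → 7 + 2 H2O. The closest known reaction is the conversion of 2,6-dialkyl-4-pyranones into 3,5-dialkyl-4-nitrophenols by nitromethane and KOt-Bu; here the same pyranone-to-arene ring transformation is asked of a 5-alkoxy pyranone with a free C6–H, twice in one molecule, which is the untested extension. Each of the two benzene rings is closed by a 6-exo-trig intramolecular nitro-aldol (Henry) addition followed by aromatising dehydration. No stereocentre is formed. Regiochemistry needs no control because first attack at either alpha-carbon leads to the same arene; the selectivity needed is for the pyranone over the CH2–O–CH2 bridge, and this is secured because excess nitromethane levels the base to the weakly basic, soft nitronate and because each phenolate formed is para to the nitro group but meta to the benzylic carbon, so it cannot expel the ether as a quinone methide.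

Step 5
Reactants: 7 bis[5-hydroxy-4-(methoxymethoxy)-2-nitrobenzyl] ether
Product: 8 bis[4,5-bis(methoxymethoxy)-2-nitrobenzyl] ether
Conditions: MOMCl, i-Pr2NEt, CH2Cl2, 0 °C to rt
Reagents that add atoms: chloromethyl methyl ether (MOMCl), COCCl
Why: The acidic 4-nitrophenol oxygens are O-alkylated cleanly under amine base (acetal protection of a phenol), which is needed because the para-aminophenol that reduction would otherwise give is prone to oxidation to a quinone imine.

Step 6
Reactants: 8 bis[4,5-bis(methoxymethoxy)-2-nitrobenzyl] ether
Product: 9 bis[2-amino-4,5-bis(methoxymethoxy)benzyl] ether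
Conditions: Fe powder, NH4Cl, EtOH/H2O, 70 °C
Reagents that add atoms: none
Why: Béchamp-type reduction with iron under nearly neutral NH4Cl buffering takes nitroarenes to anilines by stepwise electron and proton transfer, without hydrogenolysis of the benzylic C–O bonds and without acid strong enough to touch the MOM acetals.

Step 7
Reactants: 9 bis[2-amino-4,5-bis(methoxymethoxy)benzyl] ether
Product: 10 bis[2-amino-3-bromo-4,5-bis(methoxymethoxy)benzyl] ether
Conditions: NBS, MeCN, −20 to 0 °C
Reagents that add atoms: N-bromosuccinimide, O=C1CCC(=O)N1Br
Why: Electrophilic aromatic bromination is steered by the amino group, the strongest donor on each ring; its para position (C5) and one ortho position (C1) are substituted, so bromine should enter at C3, ortho to nitrogen and to O4, while C6 is meta to nitrogen and activated by one oxygen only.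

Step 8
Reactants: 10 bis[2-amino-3-bromo-4,5-bis(methoxymethoxy)benzyl] ether
Product: 12 bis[2,3-dibromo-4,5-bis(methoxymethoxy)benzyl] ether, via bis(diazonium) dibromide 11 (not isolated)
Conditions: t-BuONO, CuBr2 (excess), MeCN, 0 °C to rt
Reagents that add atoms: copper dibromide CuBr2, Br[Cu]Br (bromine of 12); tert-butyl nitrite, CC(C)(C)ON=O (second nitrogen of 11 only)
Why: Sandmeyer reaction in its aprotic form, in which the alkyl nitrite diazotises each amine, electron transfer at copper releases N2, and the aryl radical takes bromine from CuBr2; the large excess of CuBr2 should let bromine transfer outrun hydrogen abstraction from the neighbouring benzylic CH2, and the absence of aqueous acid keeps the MOM acetals.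

Step 9
Reactants: 12 bis[2,3-dibromo-4,5-bis(methoxymethoxy)benzyl] ether
Product: 14 bis(2,3-dibromo-4,5-dihydroxybenzyl) ether, via tetrakis(trimethylsilyl) ether 13 (not isolated)
Conditions: Me3SiOTf, 2,2'-bipyridyl, MeCN, 0 °C to rt; then H2O
Reagents that add atoms: trimethylsilyl trifluoromethanesulfonate, C[Si](C)(C)OS(=O)(=O)C(F)(F)F (silyl groups of 13 only, lost again on hydrolysis)
Why: The silyl triflate–bipyridyl pair turns aryl MOM acetals into aryl silyl ethers under buffered aprotic conditions (Lewis acid-mediated acetal exchange) and water then hydrolyses the Si–O bonds, so no strong Brønsted acid meets the para-hydroxybenzyl ether linkage and the C–Br bonds are untouched.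

**Compound list**

1 | kojic acid, 5-hydroxy-2-(hydroxymethyl)-4H-pyran-4-one | OCc1cc(=O)c(O)co1 | starting material
2 | 2-(hydroxymethyl)-5-(methoxymethoxy)-4H-pyran-4-one | OCc1cc(=O)c(OCOC)co1 | intermediate
3 | chlorokojic acid, 2-(chloromethyl)-5-hydroxy-4H-pyran-4-one | ClCc1cc(=O)c(O)co1 | starting material
4 | 2-(chloromethyl)-5-(methoxymethoxy)-4H-pyran-4-one | ClCc1cc(=O)c(OCOC)co1 | intermediate
5 | bis{[5-(methoxymethoxy)-4-oxo-4H-pyran-2-yl]methyl} ether | COCOc1coc(COCc2cc(=O)c(OCOC)co2)cc1=O | intermediate
6 | nitromethane | C[N+](=O)[O-] | starting material
7 | bis[5-hydroxy-4-(methoxymethoxy)-2-nitrobenzyl] ether | COCOc1cc([N+](=O)[O-])c(COCc2cc(O)c(OCOC)cc2[N+](=O)[O-])cc1O | intermediate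
8 | bis[4,5-bis(methoxymethoxy)-2-nitrobenzyl] ether | COCOc1cc([N+](=O)[O-])c(COCc2cc(OCOC)c(OCOC)cc2[N+](=O)[O-])cc1OCOC | intermediate
9 | bis[2-amino-4,5-bis(methoxymethoxy)benzyl] ether | COCOc1cc(N)c(COCc2cc(OCOC)c(OCOC)cc2N)cc1OCOC | intermediate
10 | bis[2-amino-3-bromo-4,5-bis(methoxymethoxy)benzyl] ether | COCOc1cc(COCc2cc(OCOC)c(OCOC)c(Br)c2N)c(N)c(Br)c1OCOC | intermediate
11 | 6,6'-[oxybis(methylene)]bis[2-bromo-3,4-bis(methoxymethoxy)benzenediazonium] dibromide | COCOc1cc(COCc2cc(OCOC)c(OCOC)c(Br)c2[N+]#N)c([N+]#N)c(Br)c1OCOC.[Br-].[Br-] | intermediate (not isolated)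
12 | bis[2,3-dibromo-4,5-bis(methoxymethoxy)benzyl] ether | COCOc1cc(COCc2cc(OCOC)c(OCOC)c(Br)c2Br)c(Br)c(Br)c1OCOC | intermediate
13 | bis[2,3-dibromo-4,5-bis(trimethylsilyloxy)benzyl] ether | C[Si](C)(C)Oc1cc(COCc2cc(O[Si](C)(C)C)c(O[Si](C)(C)C)c(Br)c2Br)c(Br)c(Br)c1O[Si](C)(C)C | intermediate (not isolated)
14 | bis(2,3-dibromo-4,5-dihydroxybenzyl) ether | Oc1cc(COCc2cc(O)c(O)c(Br)c2Br)c(Br)c(Br)c1O | target

**Totals**

Total step count: 9. Longest linear sequence: 8 steps (1 → 2 → 5 → 7 → 8 → 9 → 10 → 12 → 14).

**Steps most likely to fail**

Step 4 (least precedented). The acyclic tricarbonyl nitronate formed when the first ring opens may fragment by retro-Claisen cleavage or condense with itself before it closes. Conversion of the second ring may stall on a poorly soluble, half-converted polyanion, and nitromethane may be used up by self-condensation. The fallback inverts the order of ring formation and ether formation, so that one pyranone is transformed at a time. It sets out from 2 and comes back to the route at 8. Compound 2 is treated with nitromethane and KOt-Bu as in step 4 and should give [5-hydroxy-4-(methoxymethoxy)-2-nitrophenyl]methanol F1. Phenol-selective alkylation with MOMCl and K2CO3 in acetone should give [4,5-bis(methoxymethoxy)-2-nitrophenyl]methanol F2. Part of F2 is converted by Appel reaction (CBr4, PPh3, CH2Cl2, 0 °C) into 1-(bromomethyl)-4,5-bis(methoxymethoxy)-2-nitrobenzene F3. F2 and F3 are then joined with Ag2O in CH2Cl2 in the dark to give 8.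

Step 8. The aryl radical at C2 may be translocated by 1,5-hydrogen transfer from the benzylic CH2 on the far side of the ether oxygen, or may attack the second ring, in competition with bromine transfer from copper. Either path would cut or cross-link the ether, and the Lewis-acidic CuBr2 may also strip MOM groups. The fallback replaces the copper-mediated exchange by a copper-free dediazoniation of an isolated diazonium salt in a bromine-atom-donor solvent. It sets out from 10 and comes back at 12. Diazotisation with NOBF4 in MeCN at −30 °C and precipitation with ether should give 6,6'-[oxybis(methylene)]bis[2-bromo-3,4-bis(methoxymethoxy)benzenediazonium] bis(tetrafluoroborate) F4. F4 is decomposed with KOAc and 18-crown-6 in bromotrichloromethane at rt, where the solvent itself delivers bromine to the aryl radical at a concentration that should suppress the intramolecular hydrogen transfer.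

Step 3. The alkoxide may add in conjugate fashion to a pyranone ring or deprotonate the acidified CH2Cl group, which would lead to ring-opened or self-condensed material in place of the ether. The fallback forms no alkoxide and activates the electrophile in place of the nucleophile. It sets out from 2 and comes back at 5. Part of 2 is converted by Appel reaction (CBr4, PPh3, CH2Cl2, 0 °C) into 2-(bromomethyl)-5-(methoxymethoxy)-4H-pyran-4-one F5. F5 is then coupled with the free alcohol 2 by silver-assisted halide abstraction (Ag2O, 4 Å molecular sieves, CH2Cl2, dark) to give 5.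

**Further compounds**

F1 | step 4 | [5-hydroxy-4-(methoxymethoxy)-2-nitrophenyl]methanol | OCc1cc(O)c(OCOC)cc1[N+](=O)[O-]
F2 | step 4 | [4,5-bis(methoxymethoxy)-2-nitrophenyl]methanol | OCc1cc(OCOC)c(OCOC)cc1[N+](=O)[O-]
F3 | step 4 | 1-(bromomethyl)-4,5-bis(methoxymethoxy)-2-nitrobenzene | BrCc1cc(OCOC)c(OCOC)cc1[N+](=O)[O-]
F4 | step 8 | 6,6'-[oxybis(methylene)]bis[2-bromo-3,4-bis(methoxymethoxy)benzenediazonium] bis(tetrafluoroborate) | COCOc1cc(COCc2cc(OCOC)c(OCOC)c(Br)c2[N+]#N)c([N+]#N)c(Br)c1OCOC.F[B-](F)(F)F.F[B-](F)(F)F
F5 | step 3 | 2-(bromomethyl)-5-(methoxymethoxy)-4H-pyran-4-one | BrCc1cc(=O)c(OCOC)co1
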